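Cuts: first the O–Si bond on the ring B phenol, then C2–C3 and C2–O1 of the dihydrofuran (ring C) together. This is a [4+1] retron that leaves a four-atom and a one-atom partner.
Enabling feature: O1–C7a–C3a of the benzo ring (ring A) plus benzylic C3, which bears the C9H2–O–aryl arm (ring D), is the O=C–C=C array of an ortho-quinone methide. C2 with its guaiacyl ring (ring B) is one carbon that acts first as nucleophile and then as electrophile, i.e. a benzylic sulfonium ylide.
The quinone methide is stored as a racemic 2-(1-tosylalkyl)phenol, cut at C3–S (sulfinate exchange), C9–O (epoxide opening by eugenol), C3–C9 (methylene transfer) and C3–C3a (ortho-formylation of eugenol).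
The ylide is stored as the sulfonium triflate from O-silylated vanillyl alcohol and isothiocineole, a chiral sulfide made in one step from (R)-limonene.
Forward order: rings A, B and D come with eugenol and vanillin and pass through two arms (six and four steps). Ring C is the only ring formed, in the annulation, and desilylation ends the route.
Stereochemistry: nothing is set before the annulation. The sulfide fixes the attacking face of the ylide and so C2 (after inversion on closure), and the anti approach to the planar quinone methide fixes C3 trans to it.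

Key step: step 11

Assumption: the sense of induction follows the accepted model of benzylidene transfer by this sulfide (ylide aryl group turned away from the ring carbons, attack on the face remote from the gem-dimethyl carbon), which predicts (2S) with the sulfide from (R)-limonene; if a test run shows the antipode, (S)-limonene is used instead.

Step 1
Reactants: 1 eugenol (4-allyl-2-methoxyphenol)
Product: 2 5-allyl-2-hydroxy-3-methoxybenzaldehyde
Conditions: MgCl2, Et3N, (CH2O)n, MeCN, reflux; then 1 M HCl
Reagents that add atoms: paraformaldehyde (as formaldehyde), C=O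
Why: Casnati–Skattebøl ortho-formylation: the magnesium phenolate guides formaldehyde to the only free ortho position of 1 and a second formaldehyde accepts hydride to raise the new carbon to the aldehyde level, under conditions that do not touch the allyl group.

Step 2
Reactants: 2 5-allyl-2-hydroxy-3-methoxybenzaldehyde
Product: 3 5-allyl-3-methoxy-2-(methoxymethoxy)benzaldehyde
Conditions: MOMCl, iPr2NEt, CH2Cl2, 0 °C to rt
Reagents that add atoms: chloromethyl methyl ether, COCCl
Why: O-alkylation of the phenol to its MOM acetal (Williamson type), needed because a free ortho-phenoxide would quench the ylide of step 3 and attack the epoxide, and chosen because the acetal withstands the bases of steps 3 and 4 and leaves under acid that spares allyl groups.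

Step 3
Reactants: 3 5-allyl-3-methoxy-2-(methoxymethoxy)benzaldehyde
Product: 4 rac-2-[5-allyl-3-methoxy-2-(methoxymethoxy)phenyl]oxirane
Conditions: Me3SI, KOH, MeCN, trace H2O, 60 °C
Reagents that add atoms: trimethylsulfonium iodide, C[S+](C)C.[I-]
Why: Corey–Chaykovsky epoxidation of a non-enolisable aryl aldehyde with dimethylsulfonium methylide made in situ; hydroxide in MeCN is too weak to shift the allyl double bond into conjugation (as dimsyl or tert-butoxide in DMSO might), and the new centre may be racemic because step 11 erases it.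

Step 4
Reactants: 4 rac-2-[5-allyl-3-methoxy-2-(methoxymethoxy)phenyl]oxirane; 1 eugenol (1.5 equiv)
Product: 5 rac-1-[5-allyl-3-methoxy-2-(methoxymethoxy)phenyl]-2-(4-allyl-2-methoxyphenoxy)ethan-1-ol
Conditions: Cs2CO3 (0.2 equiv), DMF, 80 °C
Reagents that add atoms: none
Why: Base-catalysed SN2 opening of a terminal aryl epoxide by a phenoxide, the usual entry to 2-aryloxy-1-arylethanols, which in the absence of acid goes to the CH2 terminus, the benzylic carbon being further screened by the ortho-MOM ether.

Step 5
Reactants: 5 rac-1-[5-allyl-3-methoxy-2-(methoxymethoxy)phenyl]-2-(4-allyl-2-methoxyphenoxy)ethan-1-ol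
Product: 6 rac-4-allyl-2-[2-(4-allyl-2-methoxyphenoxy)-1-hydroxyethyl]-6-methoxyphenol
Conditions: 2 M aq. HCl, THF–iPrOH, 45 °C
Reagents that add atoms: none
Why: Acid hydrolysis of an aryl MOM acetal, which is much faster than ionisation of the benzylic alcohol because the β-aryloxy group destabilises that cation, so the alcohol, the aryl ethers and both allyl groups should persist.

Step 6
Reactants: 6 rac-4-allyl-2-[2-(4-allyl-2-methoxyphenoxy)-1-hydroxyethyl]-6-methoxyphenol
Product: 7 rac-4-allyl-2-[2-(4-allyl-2-methoxyphenoxy)-1-tosylethyl]-6-methoxyphenol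
Conditions: p-TolSO2H (1.5 equiv, freshly precipitated), TsOH·H2O (5 mol %), CH2Cl2, rt
Reagents that add atoms: p-toluenesulfinic acid, Cc1ccc(S(=O)O)cc1
Why: Acid-promoted sulfinate exchange (SN1 type), the standard preparation of 2-(1-sulfonylalkyl)phenols: the ortho-hydroxybenzylic alcohol ionises with help from the phenol oxygen and the soft sulfur atom of the sulfinic acid captures the cation to give the stable sulfone as a racemate.

Step 7
Reactants: 8 vanillin (4-hydroxy-3-methoxybenzaldehyde)
Product: 9 3-methoxy-4-[(triisopropylsilyl)oxy]benzaldehyde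
Conditions: TIPSCl, imidazole, DMF, rt
Reagents that add atoms: chlorotriisopropylsilane, CC(C)[Si](Cl)(C(C)C)C(C)C
Why: Imidazole-mediated silylation of the phenol; the bulky triisopropylsilyl ether withstands borohydride, brief strong acid and carbonate, and it keeps the para oxygen from expelling the sulfide as a para-quinone methide once the sulfonium salt meets base.

Step 8
Reactants: 9 3-methoxy-4-[(triisopropylsilyl)oxy]benzaldehyde
Product: 10 {3-methoxy-4-[(triisopropylsilyl)oxy]phenyl}methanol
Conditions: NaBH4, MeOH, 0 °C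
Reagents that add atoms: none
Why: Borohydride reduction of an aryl aldehyde to the benzylic alcohol, chemoselective and harmless to the aryl silyl ether at 0 °C.

Step 9
Reactants: 11 (R)-(+)-limonene
Product: 12 isothiocineole, (1R,4R,5R)-4,7,7-trimethyl-6-thiabicyclo[3.2.1]octane
Conditions: S8, γ-terpinene, neat, 125 °C; fractional distillation
Reagents that add atoms: sulfur, S1SSSSSSS1
Why: Known one-pot radical sulfuration of limonene (thiol-ene type cyclisation) in which sulfur and the hydrogen donor γ-terpinene deliver the elements of H2S across both double bonds; the stereocentre of limonene forces the S–C bridge onto one ring face (C1 and C5) and hydrogen abstraction sets C4.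

Step 10
Reactants: 10 {3-methoxy-4-[(triisopropylsilyl)oxy]phenyl}methanol; 12 isothiocineole
Product: 13 (1R,4R,5R)-6-{3-methoxy-4-[(triisopropylsilyl)oxy]benzyl}-4,7,7-trimethyl-6-thiabicyclo[3.2.1]octan-6-ium triflate (benzyl group exo on sulfur, on the side of the one-carbon bridge C8)
Conditions: TfOH (1.0 equiv, slow addition), CH2Cl2, −20 to 0 °C; crystallisation
Reagents that add atoms: trifluoromethanesulfonic acid, O=S(=O)(O)C(F)(F)F
Why: Acid-promoted S-alkylation of a sulfide by an alcohol (SN1 through the para-silyloxy-stabilised benzylic cation), the established access to sulfonium salts of electron-rich benzylic groups whose halides are too labile; the less hindered exo lone pair reacts to give one diastereomer at sulfur, triflate cannot dealkylate the salt, and crystallisation can raise its optical purity.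

Step 11
Reactants: 7 rac-4-allyl-2-[2-(4-allyl-2-methoxyphenoxy)-1-tosylethyl]-6-methoxyphenol; 13 vanillyl isothiocineolium triflate (1.4 equiv)
Product: 17 {4-[(2S,3R)-5-allyl-3-[(4-allyl-2-methoxyphenoxy)methyl]-7-methoxy-2,3-dihydro-1-benzofuran-2-yl]-2-methoxyphenoxy}triisopropylsilane, via ortho-quinone methide 14 (not isolated), via benzylic sulfonium ylide 15 (not isolated), via betaine 16 (not isolated)
Conditions: Cs2CO3 (3 equiv), MeCN–CH2Cl2, −20 °C, slow addition of 7 to 13 and base; chromatography, sulfide 12 recovered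
Reagents that add atoms: none
Why: Proposed new method: Cs2CO3 deprotonates the phenol of 7, which expels p-toluenesulfinate (1,4-elimination) to give the (E)-quinone methide 14, and it deprotonates 13 to the benzylic ylide 15; the ylide carbon adds to the exocyclic carbon of 14 (C2–C3) with rearomatisation to betaine 16, whose phenoxide displaces the sulfide at C2 with inversion (C2–O1). The closest known reaction types are the base-mediated [4+1] annulation of quinone methides released from 2-(1-sulfonylalkyl)phenols with carbonyl-stabilised sulfonium ylides or with ammonium ylides that carry a chiral amine as leaving group, and the benzylidene transfer from isothiocineole-derived sulfonium salts to aldehydes and imines; new is the union of a semi-stabilised chiral benzylic ylide with an alkyl-substituted quinone methide. Ring C, the only ring formed, closes by a 5-exo-tet substitution in the conformer that has sulfur anti to C3a. C2 is controlled by the sulfide, since the ylide adopts one conformation, is open only on the face remote from the gem-dimethyl carbon and adds irreversibly because aromaticity is restored; the control element sits in the leaving group because a ylide this basic would deprotonate urea or squaramide hydrogen-bond donors and would add to unbound quinone methide in any case. C3 is controlled relative to C2 by the staggered approach that places ring B anti to the C9 arm and sulfur anti to ring A, which leads to the trans ring; bond rotation in 16 cannot alter this relation, so any cis isomer stems from the other approach and is removed by chromatography here, before the phenol is freed, because its epimerisation at C2 would give the antipode. The step needs conjugate addition to outrun tautomerisation of 14 to the 2-(2-aryloxyvinyl)phenol, its dimerisation and benzyl transfer from 13 to sulfinate, which slow addition of 7 to an excess of 13 at low temperature should secure, the sulfone serving as a reservoir through reversible sulfinate addition, while allyl groups, aryl ethers and the silyl ether are inert to carbonate.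

Step 12
Reactants: 17 O-triisopropylsilyl ether of the target
Product: 18 4-[(2S,3R)-5-allyl-3-[(4-allyl-2-methoxyphenoxy)methyl]-7-methoxy-2,3-dihydro-1-benzofuran-2-yl]-2-methoxyphenol (CNP0138854.1)
Conditions: Bu4NF, AcOH (1 equiv each), THF, 0 °C
Reagents that add atoms: none
Why: Fluoride-induced cleavage of the aryl silyl ether, driven by the Si–F bond; acetic acid protonates the liberated para-phenoxide at once, so it cannot open C2–O1 through a para-quinone methide and both stereocentres stay untouched.

Compound list
1 | eugenol (4-allyl-2-methoxyphenol) | C=CCc1ccc(O)c(OC)c1 | starting material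
2 | 5-allyl-2-hydroxy-3-methoxybenzaldehyde | C=CCc1cc(OC)c(O)c(C=O)c1 | intermediate
3 | 5-allyl-3-methoxy-2-(methoxymethoxy)benzaldehyde | C=CCc1cc(OC)c(OCOC)c(C=O)c1 | intermediate
4 | rac-2-[5-allyl-3-methoxy-2-(methoxymethoxy)phenyl]oxirane | C=CCc1cc(OC)c(OCOC)c(C2CO2)c1 | intermediate
5 | rac-1-[5-allyl-3-methoxy-2-(methoxymethoxy)phenyl]-2-(4-allyl-2-methoxyphenoxy)ethan-1-ol | C=CCc1ccc(OCC(O)c2cc(CC=C)cc(OC)c2OCOC)c(OC)c1 | intermediate
6 | rac-4-allyl-2-[2-(4-allyl-2-methoxyphenoxy)-1-hydroxyethyl]-6-methoxyphenol | C=CCc1ccc(OCC(O)c2cc(CC=C)cc(OC)c2O)c(OC)c1 | intermediate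
7 | rac-4-allyl-2-[2-(4-allyl-2-methoxyphenoxy)-1-tosylethyl]-6-methoxyphenol | C=CCc1ccc(OCC(c2cc(CC=C)cc(OC)c2O)S(=O)(=O)c2ccc(C)cc2)c(OC)c1 | intermediate
8 | vanillin | COc1cc(C=O)ccc1O | starting material
9 | 3-methoxy-4-[(triisopropylsilyl)oxy]benzaldehyde | COc1cc(C=O)ccc1O[Si](C(C)C)(C(C)C)C(C)C | intermediate
10 | {3-methoxy-4-[(triisopropylsilyl)oxy]phenyl}methanol | COc1cc(CO)ccc1O[Si](C(C)C)(C(C)C)C(C)C | intermediate
11 | (R)-(+)-limonene | CC1=CC[C@@H](CC1)C(C)=C | starting material
12 | isothiocineole, (1R,4R,5R)-4,7,7-trimethyl-6-thiabicyclo[3.2.1]octane | C[C@@H]1CC[C@@H]2C[C@H]1SC2(C)C | intermediate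
13 | (1R,4R,5R)-6-{3-methoxy-4-[(triisopropylsilyl)oxy]benzyl}-4,7,7-trimethyl-6-thiabicyclo[3.2.1]octan-6-ium triflate, benzyl exo on sulfur | C[C@@H]1CC[C@@H]2C[C@H]1[S@@+](Cc1ccc(O[Si](C(C)C)(C(C)C)C(C)C)c(OC)c1)C2(C)C.[O-]S(=O)(=O)C(F)(F)F | intermediate
14 | (6E)-4-allyl-6-[2-(4-allyl-2-methoxyphenoxy)ethylidene]-2-methoxycyclohexa-2,4-dien-1-one | C=CCC1=C/C(=C\COc2ccc(CC=C)cc2OC)C(=O)C(OC)=C1 | intermediate
15 | sulfonium benzylide of 13 (carbanion on the benzylic carbon, sulfide part unchanged) | C[C@@H]1CC[C@@H]2C[C@H]1[S@@+]([CH-]c1ccc(O[Si](C(C)C)(C(C)C)C(C)C)c(OC)c1)C2(C)C | intermediate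
16 | 4-allyl-2-[(1R,2R)-3-(4-allyl-2-methoxyphenoxy)-1-{3-methoxy-4-[(triisopropylsilyl)oxy]phenyl}-1-(isothiocineol-6-ium-6-yl)propan-2-yl]-6-methoxyphenolate | C=CCc1ccc(OC[C@@H](c2cc(CC=C)cc(OC)c2[O-])[C@@H]([S@+]3C(C)(C)[C@@H]4CC[C@@H](C)[C@H]3C4)c2ccc(O[Si](C(C)C)(C(C)C)C(C)C)c(OC)c2)c(OC)c1 | intermediate
17 | {4-[(2S,3R)-5-allyl-3-[(4-allyl-2-methoxyphenoxy)methyl]-7-methoxy-2,3-dihydro-1-benzofuran-2-yl]-2-methoxyphenoxy}triisopropylsilane | C=CCc1ccc(OC[C@H]2c3cc(CC=C)cc(OC)c3O[C@@H]2c2ccc(O[Si](C(C)C)(C(C)C)C(C)C)c(OC)c2)c(OC)c1 | intermediate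
18 | 4-[(2S,3R)-5-allyl-3-[(4-allyl-2-methoxyphenoxy)methyl]-7-methoxy-2,3-dihydro-1-benzofuran-2-yl]-2-methoxyphenol | C=CCc1ccc(OC[C@H]2c3cc(CC=C)cc(OC)c3O[C@@H]2c2ccc(O)c(OC)c2)c(OC)c1 | target

Total step count: 12. Longest linear sequence: 8 steps (steps 1–6, 11, 12).

Steps most likely to fail

1. Step 11.
- What may go wrong: the bulky ylide may not tell the two faces of the quinone methide apart well enough (cis/trans mixtures). Proton exchange at C2 of the betaine may blur what the sulfide has set. The quinone methide may drain away by tautomerisation before it is intercepted.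
- Fallback, known reaction types only, from 4 and 9 back to 17: C2–C3 is made by an auxiliary-controlled aldol reaction and ring C is closed afterwards through C2–O1 alone.
- Meinwald rearrangement of epoxide 4 (InCl3 cat., THF) should give 2-[5-allyl-3-methoxy-2-(methoxymethoxy)phenyl]acetaldehyde F1. Pinnick oxidation (NaClO2, NaH2PO4, 2-methyl-2-butene, tBuOH–H2O) then gives 2-[5-allyl-3-methoxy-2-(methoxymethoxy)phenyl]acetic acid F2. DCC/DMAP coupling with (S)-4-benzyl-1,3-oxazolidin-2-one gives (4S)-3-{2-[5-allyl-3-methoxy-2-(methoxymethoxy)phenyl]acetyl}-4-benzyl-1,3-oxazolidin-2-one F3.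
- The Evans syn-aldol reaction of F3 (Bu2BOTf, iPr2NEt, CH2Cl2, −78 °C) with aldehyde 9 gives (4S)-3-[(2S,3S)-2-[5-allyl-3-methoxy-2-(methoxymethoxy)phenyl]-3-hydroxy-3-{3-methoxy-4-[(triisopropylsilyl)oxy]phenyl}propanoyl]-4-benzyl-1,3-oxazolidin-2-one F4, in which the auxiliary sets the future C3.
- LiBH4 (Et2O, H2O, 0 °C) releases the auxiliary and gives (1S,2R)-2-[5-allyl-3-methoxy-2-(methoxymethoxy)phenyl]-1-{3-methoxy-4-[(triisopropylsilyl)oxy]phenyl}propane-1,3-diol F5.
- Aqueous HCl in THF removes the MOM group and ionises the para-silyloxybenzylic alcohol. The phenol captures the cation anti to the C3 substituent, as is known for phenylcoumaran-type neolignans. This gives [(2S,3R)-5-allyl-7-methoxy-2-{3-methoxy-4-[(triisopropylsilyl)oxy]phenyl}-2,3-dihydro-1-benzofuran-3-yl]methanol F6, whatever the carbinol configuration.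
- Mitsunobu etherification of F6 with eugenol 1 (PPh3, DIAD, THF) gives 17.

2. Step 6.
- What may go wrong: ionisation may be sluggish because of the β-aryloxy group, and the cation may lose a proton to form an enol ether that then sheds the aryloxy arm.
- Fallback, from 5 back to 7: the C–S bond is made by SN2 displacement on the still protected alcohol, so no cation is involved.
- MsCl and Et3N (CH2Cl2, −20 °C) convert 5 into rac-1-[5-allyl-3-methoxy-2-(methoxymethoxy)phenyl]-2-(4-allyl-2-methoxyphenoxy)ethyl methanesulfonate F7, used crude.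
- p-TolSO2Na with Bu4NI in DMF at 40 °C gives rac-5-allyl-1-[2-(4-allyl-2-methoxyphenoxy)-1-tosylethyl]-3-methoxy-2-(methoxymethoxy)benzene F8.
- HCl in MeOH then cleaves the MOM acetal of the acid-stable sulfone to give 7.

3. Step 4.
- What may go wrong: phenoxide may also attack the benzylic carbon, and the electron-rich epoxide may rearrange or oligomerise on heating.
- Fallback, from 1 back to 6, no protecting group: the aryloxy arm is prepared as an aldehyde and joined directly to the ortho carbon of a second eugenol.
- Eugenol 1 with BrCH2CH(OEt)2 (K2CO3, DMF, 100 °C) gives 4-allyl-1-(2,2-diethoxyethoxy)-2-methoxybenzene F9. Aqueous HCl in acetone gives 2-(4-allyl-2-methoxyphenoxy)acetaldehyde F10.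
- A second portion of 1 is turned with EtMgBr into bromomagnesium 4-allyl-2-methoxyphenolate F11. In toluene F11 undergoes the chelation-directed, ortho-specific hydroxyalkylation of magnesium phenolates with F10 and gives 6 after aqueous work-up.

Further compounds
F1 | step 11 | 2-[5-allyl-3-methoxy-2-(methoxymethoxy)phenyl]acetaldehyde | C=CCc1cc(OC)c(OCOC)c(CC=O)c1
F2 | step 11 | 2-[5-allyl-3-methoxy-2-(methoxymethoxy)phenyl]acetic acid | C=CCc1cc(OC)c(OCOC)c(CC(=O)O)c1
F3 | step 11 | (4S)-3-{2-[5-allyl-3-methoxy-2-(methoxymethoxy)phenyl]acetyl}-4-benzyl-1,3-oxazolidin-2-one | C=CCc1cc(OC)c(OCOC)c(CC(=O)N2C(=O)OC[C@@H]2Cc2ccccc2)c1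
F4 | step 11 | (4S)-3-[(2S,3S)-2-[5-allyl-3-methoxy-2-(methoxymethoxy)phenyl]-3-hydroxy-3-{3-methoxy-4-[(triisopropylsilyl)oxy]phenyl}propanoyl]-4-benzyl-1,3-oxazolidin-2-one | O=C([C@@H](c1cc(CC=C)cc(OC)c1OCOC)[C@H](O)c1ccc(O[Si](C(C)C)(C(C)C)C(C)C)c(OC)c1)N1C(=O)OC[C@@H]1Cc1ccccc1
F5 | step 11 | (1S,2R)-2-[5-allyl-3-methoxy-2-(methoxymethoxy)phenyl]-1-{3-methoxy-4-[(triisopropylsilyl)oxy]phenyl}propane-1,3-diol | OC[C@@H](c1cc(CC=C)cc(OC)c1OCOC)[C@H](O)c1ccc(O[Si](C(C)C)(C(C)C)C(C)C)c(OC)c1
F6 | step 11 | [(2S,3R)-5-allyl-7-methoxy-2-{3-methoxy-4-[(triisopropylsilyl)oxy]phenyl}-2,3-dihydro-1-benzofuran-3-yl]methanol | OC[C@H]1c2cc(CC=C)cc(OC)c2O[C@@H]1c1ccc(O[Si](C(C)C)(C(C)C)C(C)C)c(OC)c1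
F7 | step 6 | rac-1-[5-allyl-3-methoxy-2-(methoxymethoxy)phenyl]-2-(4-allyl-2-methoxyphenoxy)ethyl methanesulfonate | C=CCc1ccc(OCC(OS(C)(=O)=O)c2cc(CC=C)cc(OC)c2OCOC)c(OC)c1
F8 | step 6 | rac-5-allyl-1-[2-(4-allyl-2-methoxyphenoxy)-1-tosylethyl]-3-methoxy-2-(methoxymethoxy)benzene | C=CCc1ccc(OCC(c2cc(CC=C)cc(OC)c2OCOC)S(=O)(=O)c2ccc(C)cc2)c(OC)c1
F9 | step 4 | 4-allyl-1-(2,2-diethoxyethoxy)-2-methoxybenzene | C=CCc1ccc(OCC(OCC)OCC)c(OC)c1
F10 | step 4 | 2-(4-allyl-2-methoxyphenoxy)acetaldehyde | C=CCc1ccc(OCC=O)c(OC)c1
F11 | step 4 | bromomagnesium 4-allyl-2-methoxyphenolate | C=CCc1ccc(O[Mg]Br)c(OC)c1
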